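You have 5 questions on 4 ways of running one coupling of a racemate, and the first is whether the ways differ at all.

| flask | left-handed substrate | coupling partner | catalyst | right-handed substrate | time | remark |
|---|---|---|---|---|---|---|
| dawn | 0.50 mM | 1.00 mM | 5.5 µM | 0.50 mM | 2.5 min | a closed flask charged with all of it at once and left for 2.5 min |
| summer | 0.50 mM | 1.00 mM | 5.5 µM | 0.50 mM |  | a single well-mixed tank run continuously and read at steady state, 2.5 min in it on average |
| spring | 0.50 mM | 1.00 mM | 5.5 µM | 0.50 mM |  | a single well-mixed tank run continuously and read at steady state, 12.5 min in it on average |
| autumn | 0.50 mM | 1.00 mM (fed, over 1.25 min) | 5.5 µM | 0.50 mM | 2.5 min | a stirred flask in which coupling partner is dosed at a steady rate over 1.25 min without added volume, worked up at 2.5 min |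

    coupling partner + catalyst + left-handed substrate → catalyst + left-handed product (k1 = 5.9 × 10⁶ L² mol⁻² s⁻¹)
    coupling partner + catalyst + right-handed substrate → catalyst + right-handed product (k2 = 2.2 × 10⁶ L² mol⁻² s⁻¹)
    left-handed substrate ⇌ right-handed substrate (k3 = 1.3 s⁻¹)
    coupling partner → decomposed reagent (k4 = 0.21 s⁻¹)

1. the set-up with the highest share of left-handed product in all that became left-handed product or right-handed product, at the outlet or at the end ("none" if the first two lie within 2 percentage points) (dawn / summer / spring / autumn / none)
2. share of left-handed product in all that became left-handed product or right-handed product, at the outlet or at the end, dawn
3. share of left-handed product in all that became left-handed product or right-handed product, at the outlet or at the end, summer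
4. share of left-handed product in all that became left-handed product or right-handed product, at the outlet or at the end, spring
5. share of left-handed product in all that became left-handed product or right-handed product, at the outlet or at the end, autumn

- catalyst is single-handed; left-handed substrate and right-handed substrate are mirror images of each other, charged as a racemate, each of them at the stated concentration
- the stated concentrations are those of everything mixed, before any reaction; amounts are the same in each set-up
- the feed brings no volume worth counting
- run time (dawn): 2.5 min

Turn the question round: for one set-up to beat another by 2 percentage points, something must pull the substrate off racemic. With [left-handed substrate] frozen equal to [right-handed substrate], as in the fast-racemisation limit of a dynamic kinetic resolution, the products form in the ratio of their rate constants, so the share is 72.8% in each of the 4 set-ups.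

Coupling does the pulling, since at equal concentrations it takes left-handed substrate faster than right-handed substrate. Interconversion pushes back with a half-life of 0.53 s on its forward rate alone, which is shorter than the 0.055 min of coupling partner under decomposition alone, so the imbalance can keep pace with [coupling partner].

Multiply the difference of the coupling constants by [catalyst] at 5.5 µM and [coupling partner] at its whole charge of 1.00 mM, then divide by 4 times the interconversion constant. This gives 0.391%, the skew ceiling: the excess of [right-handed substrate] over [left-handed substrate], as a fraction of their sum, at which coupling and interconversion balance with [coupling partner] at its whole charge. The share moves by 2s(1 − s) per unit of skew, where s is the share above, so the ceiling is worth 0.15 points. A gap of 2 points needs 12.9 times that. I therefore put all 4 set-ups at 72.8%, within an estimated 0.15 points, which is less than the margin, and name none as best.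

The forecast gave 72.77% for dawn, 72.83% for summer, 72.84% for spring and 72.83% for autumn, with none as best, holding that “The substrate therefore stays almost racemic”.

The simulation gives 72.8%, 72.8%, 72.8% and 72.8% in that order, and none as best. Dawn has come to rest by 2.50 min: coupling partner stands at 0% of its charge, and the skew, reckoned in proportion to [coupling partner], stands at that same fraction of the 0.391% ceiling. At 25.0 min dawn still reads 6.68% left-handed product and 2.50% right-handed product, in percent of the substrates charged, and the share stays 72.8%. A neighbour like dawn with 0.0022 mM of catalyst has a smaller skew ceiling, 0.157%, and its share reads 72.8%.

Its constants belong to no real substance; no experiment stands behind them.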